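**Retrosynthetic overview**
- Feature: ring C is a benzene with five neighbouring C-O bonds (C1-O to ring B, C2-O to ring D, OH on C3, C4 and C5) and a single C-H at C6. Rings G (C1-O-F, C2-O-H) and E (C2-O-F, C1-O-D) repeat this pattern.
- Key cut: ring C splits into a C6-C1 unit, the ethynyl ether of the A-B phenol, and a C5/C2/C3/C4 unit, a racemic 2-aryloxy-3-ethoxy-4-methoxycyclobutenone carrying protected ring D. A Danheiser benzannulation joins them.
- The same cut serves ring G (ring F ethynyl ether + ring H cyclobutenone) and, last, ring E (F-G-H ethynyl ether + a cyclobutenone on the ring D C4 oxygen of the A-D tetramer). The tetra-ortho-substituted D-O-E ether is not a realistic cross-coupling target.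
- Each aryl-O bond that ends up on C2 of ring C, C2 of ring G or C1 of ring E is made by aryloxide attack on ethyl squaryl chloride. Only the A-B ether needs an Ullmann coupling.
- Ring order: A, B, D, F and H are bought as arenes. C and G are formed in parallel, E in the fragment union, and one BBr3 step frees all 21 hydroxyls.

Key step: step 12

Assumption: the target has no stereocentre and its diaryl ethers are taken as freely rotating, so only alkene geometries of intermediates and racemic cyclobutenone centres (all erased on aromatisation) need description.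

**Ethyl squaryl chloride**

Step 1
Reactants: 1 squaric acid (3,4-dihydroxycyclobut-3-ene-1,2-dione)
Product: 2 3,4-dichlorocyclobut-3-ene-1,2-dione
Conditions: (COCl)2 (2.2 equiv), DMF (cat.), ClCH2CH2Cl, 50 °C
Reagents that add atoms: oxalyl chloride, O=C(Cl)C(=O)Cl
Why: DMF-catalysed chlorodehydroxylation of the two vinylogous carboxylic acid groups is the standard access to squaryl dichloride.

Step 2
Reactants: 2 3,4-dichlorocyclobut-3-ene-1,2-dione
Product: 3 3-chloro-4-ethoxycyclobut-3-ene-1,2-dione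
Conditions: EtOH (1.0 equiv), CH2Cl2, 0 °C to rt; evaporated and used crude
Reagents that add atoms: ethanol, CCO
Why: Addition-elimination (vinylogous acyl substitution) by one equivalent of alcohol stops at the ester chloride, because the new ethoxy group donates into the dione and slows a second exchange.

**Ring D phenol and its cyclobutenone**

Step 3
Reactants: 4 syringaldehyde
Product: 5 4-(benzyloxy)-3,5-dimethoxybenzaldehyde
Conditions: BnBr, K2CO3, DMF, rt
Reagents that add atoms: benzyl bromide, BrCc1ccccc1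
Why: Williamson etherification of the only phenol; the aldehyde has no alpha hydrogen and tolerates carbonate.

Step 4
Reactants: 5 4-(benzyloxy)-3,5-dimethoxybenzaldehyde
Product: 7 4-(benzyloxy)-3,5-dimethoxyphenol, via aryl formate 6 (not isolated)
Conditions: mCPBA, CH2Cl2, 0 °C to rt; then K2CO3 (cat.), MeOH, rt
Reagents that add atoms: mCPBA, O=C(OO)c1cccc(Cl)c1
Why: Baeyer-Villiger oxidation with aryl migration, favoured by the para alkoxy group, gives the formate, which catalytic carbonate in methanol transesterifies to the phenol.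

Step 5
Reactants: 7 4-(benzyloxy)-3,5-dimethoxyphenol; 3 3-chloro-4-ethoxycyclobut-3-ene-1,2-dione
Product: 9 rac-2-[4-(benzyloxy)-3,5-dimethoxyphenoxy]-3-ethoxy-4-hydroxycyclobut-2-en-1-one, via mixed squarate 8 (not isolated)
Conditions: 7, NaH, THF, 0 °C; cannulated into 3, THF, -78 °C; then LiAlH(OtBu)3 (1.05 equiv), -78 °C; H2O quench
Reagents that add atoms: none
Why: Aryloxide addition-elimination at the C-Cl carbon replaces an exchange on a dialkyl squarate, which would be uphill because aryloxide is the better leaving group; the 1,2-reduction known for squarate esters then strikes the carbonyl next to C-OEt, which is only a vinylogous aryl ester and the less shielded one, so the aryloxy group ends alpha to the surviving ketone and the new C4 centre is racemic.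

Step 6
Reactants: 9 rac-2-[4-(benzyloxy)-3,5-dimethoxyphenoxy]-3-ethoxy-4-hydroxycyclobut-2-en-1-one
Product: 10 rac-2-[4-(benzyloxy)-3,5-dimethoxyphenoxy]-3-ethoxy-4-methoxycyclobut-2-en-1-one
Conditions: MeI (excess), Ag2O, 4 Å MS, CH2Cl2, rt, dark
Reagents that add atoms: iodomethane, CI
Why: Purdie methylation alkylates the secondary alcohol without acid (which would expel ethanol to give a cyclobutenedione) and without strong base; the racemic centre is untouched and disappears in step 12.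

**A-B phenol and its ethynyl ether**

Step 7
Reactants: 11 4-bromo-2,6-dimethoxyphenol
Product: 12 2-(benzyloxy)-5-bromo-1,3-dimethoxybenzene
Conditions: BnBr, K2CO3, DMF, rt
Reagents that add atoms: benzyl bromide, BrCc1ccccc1
Why: Williamson etherification masks the future ring B C4 oxygen so that only one phenol is present in the coupling.

Step 8
Reactants: 12 2-(benzyloxy)-5-bromo-1,3-dimethoxybenzene; 13 2,4,6-trimethoxyphenol
Product: 14 2-(benzyloxy)-1,3-dimethoxy-5-(2,4,6-trimethoxyphenoxy)benzene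
Conditions: CuI (10 mol %), picolinic acid (20 mol %), K3PO4, DMSO, 90 °C, Ar
Reagents that add atoms: none
Why: Ligand-accelerated Ullmann diaryl ether coupling pairs a di-ortho-substituted phenol with a bromide flanked by two hydrogens, the sterically favourable combination; it is preferred to an oxidative phenol-phenol union, in which 2,6-dimethoxyphenol couples at carbon.

Step 9
Reactants: 14 2-(benzyloxy)-1,3-dimethoxy-5-(2,4,6-trimethoxyphenoxy)benzene
Product: 15 2,6-dimethoxy-4-(2,4,6-trimethoxyphenoxy)phenol (A-B phenol)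
Conditions: H2 (1 atm), 10% Pd/C, EtOAc/MeOH, rt
Reagents that add atoms: none
Why: Catalytic hydrogenolysis cleaves only the benzylic C-O bond and leaves methyl and diaryl ethers intact.

Step 10
Reactants: 15 A-B phenol
Product: 16 2-{[(E)-1,2-dichloroethenyl]oxy}-1,3-dimethoxy-5-(2,4,6-trimethoxyphenoxy)benzene
Conditions: Cl2C=CHCl, K2CO3, DMF, 70 °C
Reagents that add atoms: trichloroethylene, ClC=C(Cl)Cl
Why: Base-induced loss of HCl from trichloroethylene gives dichloroacetylene, to which the phenoxide adds anti to give the (E)-dichlorovinyl ether; the linear electrophile is insensitive to the two ortho methoxy groups.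

Step 11
Reactants: 16 (E)-dichlorovinyl ether of the A-B phenol
Product: 19 2-(ethynyloxy)-1,3-dimethoxy-5-(2,4,6-trimethoxyphenoxy)benzene, via chloroethynyl ether 17 (not isolated), via lithium acetylide 18 (not isolated)
Conditions: n-BuLi (2.5 equiv), THF, -78 to -40 °C; H2O, -78 °C; kept cold as a toluene solution
Reagents that add atoms: none
Why: Dehydrochlorination, chlorine-lithium exchange and protonation form the established dichlorovinyl ether route to terminal ynol ethers, and at -78 °C vinyl deprotonation outruns ortho-lithiation of the anisole rings.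

**Ring C**

Step 12
Reactants: 19 ethynyl ether of the A-B phenol; 10 rac-2-[4-(benzyloxy)-3,5-dimethoxyphenoxy]-3-ethoxy-4-methoxycyclobut-2-en-1-one
Product: 24 A-B-C-D tetramer phenol (ring C: C1 O-ring B; C2 O-ring D; C3 OEt; C4 OMe; C5 OH; C6 H; ring D C4 OBn), via vinylketene 20 (not isolated), via vinylcyclobutenone 21 (not isolated), via dienylketene 22 (not isolated), via cyclohexadienone 23 (not isolated)
Conditions: 10 (1.2 equiv), PhMe, 110 °C, Ar; 19 added by syringe pump, then held at 110 °C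
Reagents that add atoms: none
Why: Heating opens 10 by a conrotatory four-electron electrocyclic reaction, its C4 methoxy group turning outward, to the aryloxy(vinyl)ketene 20, whose carbonyl carbon is attacked by the unsubstituted, nucleophilic alkyne carbon of 19 so that a (2+2) cycloaddition gives 4-vinylcyclobutenone 21. Compound 21 reopens with the ring D aryloxy group turning outward and the vinyl group inward to dienylketene 22, and ring C closes by a disrotatory six-electron electrocyclisation to cyclohexadienone 23, which enolises to phenol 24. This is the Danheiser benzannulation of a cyclobutenone with an oxygen-substituted alkyne, used here with an aryloxyacetylene and a squarate-derived, fully oxygenated cyclobutenone. The bond-forming events are C5-C6 and C1-C2 (cycloaddition) and C4-C5 (electrocyclisation, rejoining the two atoms parted in the first opening), so the alkyne ends as C6 and C1, the old carbonyl as C5 and the other cyclobutenone carbons as C2, C3 and C4. No stereocentre is created in 24, the racemic centres of 10, 21 and 23 being erased on aromatisation. The selectivity needed is the orientation of the ketene-alkyne addition, which the oxygen polarisation of the ynol ether fixes so that the ring B ether lands meta to the new hydroxyl and next to the ring D ether, while slow addition of 19 keeps its self-reaction behind ketene capture.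

Step 13
Reactants: 24 A-B-C-D tetramer phenol
Product: 25 A-B-C-D tetramer methyl ether (ring C C5 OMe; ring D C4 OBn)
Conditions: MeI, K2CO3, acetone, reflux
Reagents that add atoms: iodomethane, CI
Why: Williamson methylation caps the only free phenol so that the ring D oxygen will be the sole nucleophile later.

Step 14
Reactants: 25 A-B-C-D tetramer methyl ether
Product: 26 A-B-C-D tetramer with free ring D C4 hydroxyl
Conditions: H2 (1 atm), 10% Pd/C, EtOAc/MeOH, rt
Reagents that add atoms: none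
Why: Hydrogenolysis removes the single benzyl group; nothing else in 25 is reducible under these conditions.

Step 15
Reactants: 26 A-B-C-D tetramer with free ring D C4 hydroxyl; 3 3-chloro-4-ethoxycyclobut-3-ene-1,2-dione
Product: 28 rac-3-ethoxy-4-hydroxy-2-(A-B-C-D aryloxy)cyclobut-2-en-1-one, via mixed squarate 27 (not isolated)
Conditions: 26, NaH, THF, 0 °C; cannulated into 3, THF, -78 °C; then LiAlH(OtBu)3 (1.05 equiv), -78 °C; H2O quench
Reagents that add atoms: none
Why: The di-ortho-substituted phenoxide meets an unhindered sp2 C-Cl carbon on a four-membered ring (addition-elimination), so the future D-O-E bond is made before ring E exists; the bulky hydride then reduces the carbonyl remote from the large aryloxy group as in step 5, giving a racemic carbinol.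

Step 16
Reactants: 28 rac-3-ethoxy-4-hydroxy-2-(A-B-C-D aryloxy)cyclobut-2-en-1-one
Product: 29 rac-3-ethoxy-4-methoxy-2-(A-B-C-D aryloxy)cyclobut-2-en-1-one
Conditions: MeI (excess), Ag2O, 4 Å MS, CH2Cl2, rt, dark
Reagents that add atoms: iodomethane, CI
Why: Purdie methylation as in step 6, neutral enough for the acid-sensitive hydroxycyclobutenone.

**Ring H cyclobutenone**

Step 17
Reactants: 30 3,4,5-trimethoxyphenol; 3 3-chloro-4-ethoxycyclobut-3-ene-1,2-dione
Product: 32 rac-3-ethoxy-4-hydroxy-2-(3,4,5-trimethoxyphenoxy)cyclobut-2-en-1-one, via mixed squarate 31 (not isolated)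
Conditions: 30, NaH, THF, 0 °C; cannulated into 3, THF, -78 °C; then LiAlH(OtBu)3 (1.05 equiv), -78 °C; H2O quench
Reagents that add atoms: none
Why: Same addition-elimination and regioselective 1,2-reduction of the more electrophilic vinylogous aryl ester carbonyl as in step 5, giving the racemic carbinol.

Step 18
Reactants: 32 rac-3-ethoxy-4-hydroxy-2-(3,4,5-trimethoxyphenoxy)cyclobut-2-en-1-one
Product: 33 rac-3-ethoxy-4-methoxy-2-(3,4,5-trimethoxyphenoxy)cyclobut-2-en-1-one
Conditions: MeI (excess), Ag2O, 4 Å MS, CH2Cl2, rt, dark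
Reagents that add atoms: iodomethane, CI
Why: Purdie methylation as in step 6.

**Ring F ethynyl ether, ring G and the F-G-H ethynyl ether**

Step 19
Reactants: 34 3-hydroxy-4,5-dimethoxybenzaldehyde
Product: 35 3-{[(E)-1,2-dichloroethenyl]oxy}-4,5-dimethoxybenzaldehyde
Conditions: Cl2C=CHCl, K2CO3, DMF, 70 °C
Reagents that add atoms: trichloroethylene, ClC=C(Cl)Cl
Why: Anti addition of the phenoxide to dichloroacetylene made in situ, as in step 10; the dichlorovinyl ether serves both as the masked alkyne and as the protecting group of the ring F C5 oxygen, and the non-enolisable aldehyde tolerates carbonate.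

Step 20
Reactants: 35 3-{[(E)-1,2-dichloroethenyl]oxy}-4,5-dimethoxybenzaldehyde
Product: 37 3-{[(E)-1,2-dichloroethenyl]oxy}-4,5-dimethoxyphenol, via aryl formate 36 (not isolated)
Conditions: mCPBA, NaHCO3 (buffer), CH2Cl2, 0 °C to rt; then K2CO3 (cat.), MeOH, rt
Reagents that add atoms: mCPBA, O=C(OO)c1cccc(Cl)c1
Why: Baeyer-Villiger oxidation with aryl migration, helped by the para methoxy group, is faster than epoxidation of an alkene deactivated by two chlorines, and the vinyl ether resists catalytic carbonate in methanol.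

Step 21
Reactants: 37 3-{[(E)-1,2-dichloroethenyl]oxy}-4,5-dimethoxyphenol
Product: 38 5-(benzyloxy)-1-{[(E)-1,2-dichloroethenyl]oxy}-2,3-dimethoxybenzene
Conditions: BnBr, K2CO3, DMF, rt
Reagents that add atoms: benzyl bromide, BrCc1ccccc1
Why: Williamson etherification of the ring F C1 oxygen under the same base and solvent in which the dichlorovinyl ether was formed, and at a lower temperature.

Step 22
Reactants: 38 5-(benzyloxy)-1-{[(E)-1,2-dichloroethenyl]oxy}-2,3-dimethoxybenzene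
Product: 41 5-(benzyloxy)-1-(ethynyloxy)-2,3-dimethoxybenzene, via chloroethynyl ether 39 (not isolated), via lithium acetylide 40 (not isolated)
Conditions: n-BuLi (2.5 equiv), THF, -78 to -40 °C; H2O, -78 °C; kept cold as a toluene solution
Reagents that add atoms: none
Why: Dehydrochlorination, chlorine-lithium exchange and protonation as in step 11; the benzyl ether is inert to n-BuLi at this temperature.

Step 23
Reactants: 41 5-(benzyloxy)-1-(ethynyloxy)-2,3-dimethoxybenzene; 33 rac-3-ethoxy-4-methoxy-2-(3,4,5-trimethoxyphenoxy)cyclobut-2-en-1-one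
Product: 46 5-[5-(benzyloxy)-2,3-dimethoxyphenoxy]-3-ethoxy-2-methoxy-4-(3,4,5-trimethoxyphenoxy)phenol (F-G-H trimer phenol), via vinylketene 42 (not isolated), via vinylcyclobutenone 43 (not isolated), via dienylketene 44 (not isolated), via cyclohexadienone 45 (not isolated)
Conditions: 33 (1.2 equiv), PhMe, 110 °C, Ar; 41 added by syringe pump, then held at 110 °C
Reagents that add atoms: none
Why: The Danheiser benzannulation cascade of step 12 (ring opening, (2+2) addition, reopening, six-electron closure, enolisation) builds ring G, the alkyne giving C6 and C1 and the ynol ether polarity again placing the ring F ether beside the ring H ether.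

Step 24
Reactants: 46 F-G-H trimer phenol
Product: 47 1-[5-(benzyloxy)-2,3-dimethoxyphenoxy]-3-ethoxy-4,5-dimethoxy-2-(3,4,5-trimethoxyphenoxy)benzene
Conditions: MeI, K2CO3, acetone, reflux
Reagents that add atoms: iodomethane, CI
Why: Williamson methylation caps the ring G C5 hydroxyl before the ring F oxygen is released.

Step 25
Reactants: 47 F-G-H trimer methyl ether
Product: 48 3-[3-ethoxy-4,5-dimethoxy-2-(3,4,5-trimethoxyphenoxy)phenoxy]-4,5-dimethoxyphenol
Conditions: H2 (1 atm), 10% Pd/C, EtOAc/MeOH, rt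
Reagents that add atoms: none
Why: Hydrogenolysis of the only benzyl ether frees the ring F C1 hydroxyl.

Step 26
Reactants: 48 F-G-H trimer with free ring F C1 hydroxyl
Product: 49 (E)-1,2-dichlorovinyl ether of the F-G-H trimer
Conditions: Cl2C=CHCl, K2CO3, DMF, 70 °C
Reagents that add atoms: trichloroethylene, ClC=C(Cl)Cl
Why: Anti addition of an unhindered phenoxide to dichloroacetylene made in situ, as in step 10.

Step 27
Reactants: 49 (E)-1,2-dichlorovinyl ether of the F-G-H trimer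
Product: 52 ethynyl ether of the F-G-H trimer, via chloroethynyl ether 50 (not isolated), via lithium acetylide 51 (not isolated)
Conditions: n-BuLi (2.5 equiv), THF, -78 to -40 °C; H2O, -78 °C; kept cold as a toluene solution
Reagents that add atoms: none
Why: Same dehydrochlorination, chlorine-lithium exchange and protonation as in step 11.

**Union through ring E and deprotection**

Step 28
Reactants: 52 ethynyl ether of the F-G-H trimer; 29 rac-3-ethoxy-4-methoxy-2-(A-B-C-D aryloxy)cyclobut-2-en-1-one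
Product: 57 protected octamer phenol (ring E: C1 O-ring D; C2 O-ring F; C3 H; C4 OH; C5 OMe; C6 OEt), via vinylketene 53 (not isolated), via vinylcyclobutenone 54 (not isolated), via dienylketene 55 (not isolated), via cyclohexadienone 56 (not isolated)
Conditions: 29 (1.0 equiv), PhMe, 110 °C, Ar; 52 (1.3 equiv) added by syringe pump, then held at 110 °C
Reagents that add atoms: none
Why: A third Danheiser benzannulation joins the two halves while it builds ring E by six-electron electrocyclisation, the alkyne giving C3 and C2, the old carbonyl C4 and the remaining cyclobutenone carbons C1, C6 and C5, with regiochemistry again set by the ynol ether polarity.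

Step 29
Reactants: 57 protected octamer phenol
Product: 58 target octamer CNP0309601.0
Conditions: BBr3 (40 equiv), CH2Cl2, -78 °C to rt, Ar; H2O, 0 °C; degassed solvents, reversed-phase purification
Reagents that add atoms: none
Why: Lewis-acid ether cleavage with BBr3 breaks the 17 methyl and 3 ethyl O-alkyl bonds by bromide attack on the alkyl carbon, whereas the seven diaryl ether bonds offer no sp3 carbon and survive.

**Compound list**
1 | squaric acid | OC1=C(O)C(=O)C1=O | starting material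
2 | 3,4-dichlorocyclobut-3-ene-1,2-dione | ClC1=C(Cl)C(=O)C1=O | intermediate
3 | 3-chloro-4-ethoxycyclobut-3-ene-1,2-dione | CCOC1=C(Cl)C(=O)C1=O | intermediate
4 | syringaldehyde | COc1cc(C=O)cc(OC)c1O | starting material
5 | 4-(benzyloxy)-3,5-dimethoxybenzaldehyde | COc1cc(C=O)cc(OC)c1OCc1ccccc1 | intermediate
6 | 4-(benzyloxy)-3,5-dimethoxyphenyl formate | COc1cc(OC=O)cc(OC)c1OCc1ccccc1 | intermediate
7 | 4-(benzyloxy)-3,5-dimethoxyphenol | COc1cc(O)cc(OC)c1OCc1ccccc1 | intermediate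
8 | 3-[4-(benzyloxy)-3,5-dimethoxyphenoxy]-4-ethoxycyclobut-3-ene-1,2-dione | CCOC1=C(Oc2cc(OC)c(OCc3ccccc3)c(OC)c2)C(=O)C1=O | intermediate
9 | rac-2-[4-(benzyloxy)-3,5-dimethoxyphenoxy]-3-ethoxy-4-hydroxycyclobut-2-en-1-one | CCOC1=C(Oc2cc(OC)c(OCc3ccccc3)c(OC)c2)C(=O)C1O | intermediate
10 | rac-2-[4-(benzyloxy)-3,5-dimethoxyphenoxy]-3-ethoxy-4-methoxycyclobut-2-en-1-one | CCOC1=C(Oc2cc(OC)c(OCc3ccccc3)c(OC)c2)C(=O)C1OC | intermediate
11 | 4-bromo-2,6-dimethoxyphenol | COc1cc(Br)cc(OC)c1O | starting material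
12 | 2-(benzyloxy)-5-bromo-1,3-dimethoxybenzene | COc1cc(Br)cc(OC)c1OCc1ccccc1 | intermediate
13 | 2,4,6-trimethoxyphenol | COc1cc(OC)c(O)c(OC)c1 | starting material
14 | 2-(benzyloxy)-1,3-dimethoxy-5-(2,4,6-trimethoxyphenoxy)benzene | COc1cc(Oc2c(OC)cc(OC)cc2OC)cc(OC)c1OCc1ccccc1 | intermediate
15 | 2,6-dimethoxy-4-(2,4,6-trimethoxyphenoxy)phenol (A-B phenol) | Oc1c(OC)cc(Oc2c(OC)cc(OC)cc2OC)cc1OC | intermediate
16 | 2-{[(E)-1,2-dichloroethenyl]oxy}-1,3-dimethoxy-5-(2,4,6-trimethoxyphenoxy)benzene | Cl/C=C(/Cl)Oc1c(OC)cc(Oc2c(OC)cc(OC)cc2OC)cc1OC | intermediate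
17 | 2-[(chloroethynyl)oxy]-1,3-dimethoxy-5-(2,4,6-trimethoxyphenoxy)benzene | ClC#COc1c(OC)cc(Oc2c(OC)cc(OC)cc2OC)cc1OC | intermediate
18 | lithium acetylide of 19 | [Li]C#COc1c(OC)cc(Oc2c(OC)cc(OC)cc2OC)cc1OC | intermediate
19 | 2-(ethynyloxy)-1,3-dimethoxy-5-(2,4,6-trimethoxyphenoxy)benzene | C#COc1c(OC)cc(Oc2c(OC)cc(OC)cc2OC)cc1OC | intermediate
20 | (3Z)-2-[4-(benzyloxy)-3,5-dimethoxyphenoxy]-3-ethoxy-4-methoxybuta-1,3-dien-1-one (OMe trans to C2) | O=C=C(Oc1cc(OC)c(OCc2ccccc2)c(OC)c1)/C(OCC)=C/OC | intermediate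
21 | rac-4-(ring D aryloxy)-3-(A-B aryloxy)-4-[(Z)-1-ethoxy-2-methoxyethenyl]cyclobut-2-en-1-one | O=C1C=C(Oc2c(OC)cc(Oc3c(OC)cc(OC)cc3OC)cc2OC)C1(Oc1cc(OC)c(OCc2ccccc2)c(OC)c1)/C(OCC)=C/OC | intermediate
22 | (3Z,5Z)-3-(A-B aryloxy)-4-(ring D aryloxy)-5-ethoxy-6-methoxyhexa-1,3,5-trien-1-one | O=C=C/C(Oc1c(OC)cc(Oc2c(OC)cc(OC)cc2OC)cc1OC)=C(Oc1cc(OC)c(OCc2ccccc2)c(OC)c1)\C(OCC)=C\OC | intermediate
23 | rac-3-(A-B aryloxy)-4-(ring D aryloxy)-5-ethoxy-6-methoxycyclohexa-2,4-dien-1-one | O=C1C=C(Oc2c(OC)cc(Oc3c(OC)cc(OC)cc3OC)cc2OC)C(Oc2cc(OC)c(OCc3ccccc3)c(OC)c2)=C(OCC)C1OC | intermediate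
24 | 4-[4-(benzyloxy)-3,5-dimethoxyphenoxy]-5-[2,6-dimethoxy-4-(2,4,6-trimethoxyphenoxy)phenoxy]-3-ethoxy-2-methoxyphenol | Oc1cc(Oc2c(OC)cc(Oc3c(OC)cc(OC)cc3OC)cc2OC)c(Oc2cc(OC)c(OCc3ccccc3)c(OC)c2)c(OCC)c1OC | intermediate
25 | 2-[4-(benzyloxy)-3,5-dimethoxyphenoxy]-1-[2,6-dimethoxy-4-(2,4,6-trimethoxyphenoxy)phenoxy]-3-ethoxy-4,5-dimethoxybenzene | COc1cc(Oc2c(OC)cc(Oc3c(OC)cc(OC)cc3OC)cc2OC)c(Oc2cc(OC)c(OCc3ccccc3)c(OC)c2)c(OCC)c1OC | intermediate
26 | 4-{2-[2,6-dimethoxy-4-(2,4,6-trimethoxyphenoxy)phenoxy]-6-ethoxy-4,5-dimethoxyphenoxy}-2,6-dimethoxyphenol | COc1cc(Oc2c(OC)cc(Oc3c(OC)cc(OC)cc3OC)cc2OC)c(Oc2cc(OC)c(O)c(OC)c2)c(OCC)c1OC | intermediate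
27 | 3-ethoxy-4-(A-B-C-D aryloxy)cyclobut-3-ene-1,2-dione (ester of the ring D C4 oxygen of 26) | CCOC4=C(Oc1c(OC)cc(Oc2c(OCC)c(OC)c(OC)cc2Oc2c(OC)cc(Oc3c(OC)cc(OC)cc3OC)cc2OC)cc1OC)C(=O)C4=O | intermediate
28 | rac-3-ethoxy-4-hydroxy-2-(A-B-C-D aryloxy)cyclobut-2-en-1-one | CCOC4=C(Oc1c(OC)cc(Oc2c(OCC)c(OC)c(OC)cc2Oc2c(OC)cc(Oc3c(OC)cc(OC)cc3OC)cc2OC)cc1OC)C(=O)C4O | intermediate
29 | rac-3-ethoxy-4-methoxy-2-(A-B-C-D aryloxy)cyclobut-2-en-1-one | CCOC4=C(Oc1c(OC)cc(Oc2c(OCC)c(OC)c(OC)cc2Oc2c(OC)cc(Oc3c(OC)cc(OC)cc3OC)cc2OC)cc1OC)C(=O)C4OC | intermediate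
30 | 3,4,5-trimethoxyphenol | COc1cc(O)cc(OC)c1OC | starting material
31 | 3-ethoxy-4-(3,4,5-trimethoxyphenoxy)cyclobut-3-ene-1,2-dione | CCOC1=C(Oc2cc(OC)c(OC)c(OC)c2)C(=O)C1=O | intermediate
32 | rac-3-ethoxy-4-hydroxy-2-(3,4,5-trimethoxyphenoxy)cyclobut-2-en-1-one | CCOC1=C(Oc2cc(OC)c(OC)c(OC)c2)C(=O)C1O | intermediate
33 | rac-3-ethoxy-4-methoxy-2-(3,4,5-trimethoxyphenoxy)cyclobut-2-en-1-one | CCOC1=C(Oc2cc(OC)c(OC)c(OC)c2)C(=O)C1OC | intermediate
34 | 3-hydroxy-4,5-dimethoxybenzaldehyde | COc1cc(C=O)cc(O)c1OC | starting material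
35 | 3-{[(E)-1,2-dichloroethenyl]oxy}-4,5-dimethoxybenzaldehyde | Cl/C=C(/Cl)Oc1cc(C=O)cc(OC)c1OC | intermediate
36 | 3-{[(E)-1,2-dichloroethenyl]oxy}-4,5-dimethoxyphenyl formate | Cl/C=C(/Cl)Oc1cc(OC=O)cc(OC)c1OC | intermediate
37 | 3-{[(E)-1,2-dichloroethenyl]oxy}-4,5-dimethoxyphenol | Cl/C=C(/Cl)Oc1cc(O)cc(OC)c1OC | intermediate
38 | 5-(benzyloxy)-1-{[(E)-1,2-dichloroethenyl]oxy}-2,3-dimethoxybenzene | Cl/C=C(/Cl)Oc1cc(OCc2ccccc2)cc(OC)c1OC | intermediate
39 | 5-(benzyloxy)-1-[(chloroethynyl)oxy]-2,3-dimethoxybenzene | ClC#COc1cc(OCc2ccccc2)cc(OC)c1OC | intermediate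
40 | lithium acetylide of 41 | [Li]C#COc1cc(OCc2ccccc2)cc(OC)c1OC | intermediate
41 | 5-(benzyloxy)-1-(ethynyloxy)-2,3-dimethoxybenzene | C#COc1cc(OCc2ccccc2)cc(OC)c1OC | intermediate
42 | (3Z)-3-ethoxy-4-methoxy-2-(3,4,5-trimethoxyphenoxy)buta-1,3-dien-1-one | O=C=C(Oc1cc(OC)c(OC)c(OC)c1)/C(OCC)=C/OC | intermediate
43 | rac-3-(ring F aryloxy)-4-(ring H aryloxy)-4-[(Z)-1-ethoxy-2-methoxyethenyl]cyclobut-2-en-1-one | O=C1C=C(Oc2cc(OCc3ccccc3)cc(OC)c2OC)C1(Oc1cc(OC)c(OC)c(OC)c1)/C(OCC)=C/OC | intermediate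
44 | (3Z,5Z)-3-(ring F aryloxy)-4-(ring H aryloxy)-5-ethoxy-6-methoxyhexa-1,3,5-trien-1-one | O=C=C/C(Oc1cc(OCc2ccccc2)cc(OC)c1OC)=C(Oc1cc(OC)c(OC)c(OC)c1)\C(OCC)=C\OC | intermediate
45 | rac-3-(ring F aryloxy)-4-(ring H aryloxy)-5-ethoxy-6-methoxycyclohexa-2,4-dien-1-one | O=C1C=C(Oc2cc(OCc3ccccc3)cc(OC)c2OC)C(Oc2cc(OC)c(OC)c(OC)c2)=C(OCC)C1OC | intermediate
46 | 5-[5-(benzyloxy)-2,3-dimethoxyphenoxy]-3-ethoxy-2-methoxy-4-(3,4,5-trimethoxyphenoxy)phenol | Oc1cc(Oc2cc(OCc3ccccc3)cc(OC)c2OC)c(Oc2cc(OC)c(OC)c(OC)c2)c(OCC)c1OC | intermediate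
47 | 1-[5-(benzyloxy)-2,3-dimethoxyphenoxy]-3-ethoxy-4,5-dimethoxy-2-(3,4,5-trimethoxyphenoxy)benzene | COc1cc(Oc2cc(OCc3ccccc3)cc(OC)c2OC)c(Oc2cc(OC)c(OC)c(OC)c2)c(OCC)c1OC | intermediate
48 | 3-[3-ethoxy-4,5-dimethoxy-2-(3,4,5-trimethoxyphenoxy)phenoxy]-4,5-dimethoxyphenol | COc1cc(Oc2cc(O)cc(OC)c2OC)c(Oc2cc(OC)c(OC)c(OC)c2)c(OCC)c1OC | intermediate
49 | (E)-1,2-dichlorovinyl ether of 48 | Cl/C=C(/Cl)Oc1cc(OC)c(OC)c(Oc2cc(OC)c(OC)c(OCC)c2Oc2cc(OC)c(OC)c(OC)c2)c1 | intermediate
50 | chloroethynyl ether of 48 | ClC#COc1cc(OC)c(OC)c(Oc2cc(OC)c(OC)c(OCC)c2Oc2cc(OC)c(OC)c(OC)c2)c1 | intermediate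
51 | lithium acetylide of 52 | [Li]C#COc1cc(OC)c(OC)c(Oc2cc(OC)c(OC)c(OCC)c2Oc2cc(OC)c(OC)c(OC)c2)c1 | intermediate
52 | ethynyl ether of 48 (F-G-H ethynyl ether) | C#COc1cc(OC)c(OC)c(Oc2cc(OC)c(OC)c(OCC)c2Oc2cc(OC)c(OC)c(OC)c2)c1 | intermediate
53 | (3Z)-2-(A-B-C-D aryloxy)-3-ethoxy-4-methoxybuta-1,3-dien-1-one | O=C=C(Oc1c(OC)cc(Oc2c(OCC)c(OC)c(OC)cc2Oc2c(OC)cc(Oc3c(OC)cc(OC)cc3OC)cc2OC)cc1OC)/C(OCC)=C/OC | intermediate
54 | rac-3-(F-G-H aryloxy)-4-(A-B-C-D aryloxy)-4-[(Z)-1-ethoxy-2-methoxyethenyl]cyclobut-2-en-1-one | O=C4C=C(Oc1cc(OC)c(OC)c(Oc2cc(OC)c(OC)c(OCC)c2Oc2cc(OC)c(OC)c(OC)c2)c1)C4(Oc1c(OC)cc(Oc2c(OCC)c(OC)c(OC)cc2Oc2c(OC)cc(Oc3c(OC)cc(OC)cc3OC)cc2OC)cc1OC)/C(OCC)=C/OC | intermediate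
55 | (3Z,5Z)-3-(F-G-H aryloxy)-4-(A-B-C-D aryloxy)-5-ethoxy-6-methoxyhexa-1,3,5-trien-1-one | O=C=C/C(Oc1cc(OC)c(OC)c(Oc2cc(OC)c(OC)c(OCC)c2Oc2cc(OC)c(OC)c(OC)c2)c1)=C(Oc1c(OC)cc(Oc2c(OCC)c(OC)c(OC)cc2Oc2c(OC)cc(Oc3c(OC)cc(OC)cc3OC)cc2OC)cc1OC)\C(OCC)=C\OC | intermediate
56 | rac-3-(F-G-H aryloxy)-4-(A-B-C-D aryloxy)-5-ethoxy-6-methoxycyclohexa-2,4-dien-1-one | O=C4C=C(Oc1cc(OC)c(OC)c(Oc2cc(OC)c(OC)c(OCC)c2Oc2cc(OC)c(OC)c(OC)c2)c1)C(Oc1c(OC)cc(Oc2c(OCC)c(OC)c(OC)cc2Oc2c(OC)cc(Oc3c(OC)cc(OC)cc3OC)cc2OC)cc1OC)=C(OCC)C4OC | intermediate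
57 | protected octamer phenol (17 OMe, 3 OEt, free ring E C4 OH) | Oc4cc(Oc1cc(OC)c(OC)c(Oc2cc(OC)c(OC)c(OCC)c2Oc2cc(OC)c(OC)c(OC)c2)c1)c(Oc1c(OC)cc(Oc2c(OCC)c(OC)c(OC)cc2Oc2c(OC)cc(Oc3c(OC)cc(OC)cc3OC)cc2OC)cc1OC)c(OCC)c4OC | intermediate
58 | CNP0309601.0 | Oc1cc(O)c(Oc2cc(O)c(Oc3cc(O)c(O)c(O)c3Oc3cc(O)c(Oc4c(Oc5cc(O)c(O)c(Oc6cc(O)c(O)c(O)c6Oc6cc(O)c(O)c(O)c6)c5)cc(O)c(O)c4O)c(O)c3)c(O)c2)c(O)c1 | target

**Totals**
- Total step count: 29.
- Longest linear sequence: 12 steps (steps 7 to 16, then 28 and 29).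

**Steps most likely to fail**

1. Step 12.
   - Risk: the terminal aryl ethynyl ether may oligomerise, or add to the phenol being formed. Either could be faster than capture of the vinylketene, whose release from a vinylogous ester type cyclobutenone needs prolonged heating.
   - Fallback: it sets out from 10 and comes back at 25. It keeps the cyclobutenone but installs the ring B ether after ring C exists.
   - Compound 10 is heated in toluene with (triisopropylsilyloxy)acetylene, the more nucleophilic and thermally robust siloxyalkyne partner of this benzannulation. This gives the C-D resorcinol monosilyl ether F1.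
   - MeI and K2CO3 in acetone give the methyl ether F2, and Bu4NF in THF frees the ring C C1 phenol F3.
   - Coupling of F3 with commercial 4-bromo-3,5-dimethoxybenzaldehyde (CuI, picolinic acid, K3PO4, DMSO), whose bromide is activated by the para formyl group, gives the aldehyde F4.
   - Baeyer-Villiger oxidation with mCPBA gives the aryl formate F5, and methanolysis gives the B-C-D phenol F6.
   - An Ullmann coupling of this unhindered phenol with 2-iodo-1,3,5-trimethoxybenzene (CuI, N,N-dimethylglycine, Cs2CO3, dioxane) delivers 25.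

2. Step 28.
   - Risk: two large partners are used near equimolar ratio, and the 2,6-dimethoxyaryloxy group crowds the ketene alpha carbon. The (2+2) capture may therefore be slow, and the ketene may be lost by dimerisation or by acylation of the product phenol.
   - Fallback: it sets out from 29 and 48 and comes back at 58. It builds ring E with a small alkyne and forms only the unhindered E-O-F bond (ring F C1 has two ortho hydrogens) by cross-coupling.
   - Compound 29 is heated with (triisopropylsilyloxy)acetylene to give the A-E pentamer phenol silyl ether F7.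
   - MeI and K2CO3 give its methyl ether F8, and Bu4NF gives the ring E C2 phenol F9.
   - Compound 48 is converted with Tf2O and pyridine into the F-G-H aryl triflate F10.
   - Palladium-catalysed diaryl ether formation (Pd(OAc)2, t-BuXPhos, K3PO4, toluene, 100 °C) joins F9 and F10 to the fully alkylated octamer F11.
   - BBr3 under the conditions of step 29 converts F11 into 58.

3. Step 29.
   - Risk: cleavage of twenty ethers may stall as insoluble aryl borates precipitate. The pyrogallol-type rings may also oxidise in air during isolation of the free polyphenol.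
   - Fallback: it sets out from 57 and comes back at 58 by a derivatise, purify and release sequence in which the crude polyphenol is never isolated.
   - After the BBr3 treatment and quench, the residue is acetylated exhaustively (Ac2O, pyridine, DMAP) to the henicosaacetate F12.
   - F12 is stable to air and can be chromatographed on silica. Fractions that still carry alkyl groups are returned to BBr3.
   - Zemplén deacetylation (NaOMe cat., MeOH, Ar, then acidic resin) releases 58.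

**Further compounds**
F1 | step 12 | 4-[4-(benzyloxy)-3,5-dimethoxyphenoxy]-3-ethoxy-2-methoxy-5-[(triisopropylsilyl)oxy]phenol | Oc1cc(O[Si](C(C)C)(C(C)C)C(C)C)c(Oc2cc(OC)c(OCc3ccccc3)c(OC)c2)c(OCC)c1OC
F2 | step 12 | {2-[4-(benzyloxy)-3,5-dimethoxyphenoxy]-3-ethoxy-4,5-dimethoxyphenoxy}triisopropylsilane | COc1cc(O[Si](C(C)C)(C(C)C)C(C)C)c(Oc2cc(OC)c(OCc3ccccc3)c(OC)c2)c(OCC)c1OC
F3 | step 12 | 2-[4-(benzyloxy)-3,5-dimethoxyphenoxy]-3-ethoxy-4,5-dimethoxyphenol | COc1cc(O)c(Oc2cc(OC)c(OCc3ccccc3)c(OC)c2)c(OCC)c1OC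
F4 | step 12 | 4-{2-[4-(benzyloxy)-3,5-dimethoxyphenoxy]-3-ethoxy-4,5-dimethoxyphenoxy}-3,5-dimethoxybenzaldehyde | COc1cc(Oc2c(OC)cc(C=O)cc2OC)c(Oc2cc(OC)c(OCc3ccccc3)c(OC)c2)c(OCC)c1OC
F5 | step 12 | 4-{2-[4-(benzyloxy)-3,5-dimethoxyphenoxy]-3-ethoxy-4,5-dimethoxyphenoxy}-3,5-dimethoxyphenyl formate | COc1cc(Oc2c(OC)cc(OC=O)cc2OC)c(Oc2cc(OC)c(OCc3ccccc3)c(OC)c2)c(OCC)c1OC
F6 | step 12 | 4-{2-[4-(benzyloxy)-3,5-dimethoxyphenoxy]-3-ethoxy-4,5-dimethoxyphenoxy}-3,5-dimethoxyphenol | COc1cc(Oc2c(OC)cc(O)cc2OC)c(Oc2cc(OC)c(OCc3ccccc3)c(OC)c2)c(OCC)c1OC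
F7 | step 28 | A-E pentamer phenol silyl ether (ring E: C1 O-ring D; C2 OSi(iPr)3; C4 OH; C5 OMe; C6 OEt) | Oc4cc(O[Si](C(C)C)(C(C)C)C(C)C)c(Oc1c(OC)cc(Oc2c(OCC)c(OC)c(OC)cc2Oc2c(OC)cc(Oc3c(OC)cc(OC)cc3OC)cc2OC)cc1OC)c(OCC)c4OC
F8 | step 28 | A-E pentamer silyl ether with ring E C4 OMe | COc4cc(O[Si](C(C)C)(C(C)C)C(C)C)c(Oc1c(OC)cc(Oc2c(OCC)c(OC)c(OC)cc2Oc2c(OC)cc(Oc3c(OC)cc(OC)cc3OC)cc2OC)cc1OC)c(OCC)c4OC
F9 | step 28 | A-E pentamer with free ring E C2 hydroxyl | COc4cc(O)c(Oc1c(OC)cc(Oc2c(OCC)c(OC)c(OC)cc2Oc2c(OC)cc(Oc3c(OC)cc(OC)cc3OC)cc2OC)cc1OC)c(OCC)c4OC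
F10 | step 28 | trifluoromethanesulfonate of 48 | O=S(=O)(Oc1cc(OC)c(OC)c(Oc2cc(OC)c(OC)c(OCC)c2Oc2cc(OC)c(OC)c(OC)c2)c1)C(F)(F)F
F11 | step 28 | fully alkylated octamer (18 OMe, 3 OEt) | COc4cc(Oc1cc(OC)c(OC)c(Oc2cc(OC)c(OC)c(OCC)c2Oc2cc(OC)c(OC)c(OC)c2)c1)c(Oc1c(OC)cc(Oc2c(OCC)c(OC)c(OC)cc2Oc2c(OC)cc(Oc3c(OC)cc(OC)cc3OC)cc2OC)cc1OC)c(OCC)c4OC
F12 | step 29 | henicosaacetate of 58 | CC(=O)Oc4cc(Oc1cc(OC(C)=O)c(OC(C)=O)c(Oc2cc(OC(C)=O)c(OC(C)=O)c(OC(C)=O)c2Oc2cc(OC(C)=O)c(OC(C)=O)c(OC(C)=O)c2)c1)c(Oc1c(OC(C)=O)cc(Oc2c(OC(C)=O)c(OC(C)=O)c(OC(C)=O)cc2Oc2c(OC(C)=O)cc(Oc3c(OC(C)=O)cc(OC(C)=O)cc3OC(C)=O)cc2OC(C)=O)cc1OC(C)=O)c(OC(C)=O)c4OC(C)=O
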